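Its constants stand for no real mixture; what happens was integrated by code.

At most 33.7% of the charged E can enter solution in 10 s: that is what its dissolving delivers into a solution kept empty.

    J ⇌ D (K1 = 3.8, k1 = 0.11 s⁻¹)
    X + J → X.J (k2 = 0.87 M⁻¹ s⁻¹)
    X.J ⇌ L (K3 = 1.1, k3 = 0.11 s⁻¹)
    E ⇌ X, rate k4*(cs4 - [X]) while solid is left; crystals form when [X] > cs4 (cs4 = 0.48 M, k4 = 0.040 s⁻¹)
    G ⇌ J, rate k5*(csat - [J]) (k5 = 1.7 s⁻¹, csat = 74 mM)
    J + X.J → J.X.J (k6 = 1.5 M⁻¹ s⁻¹)

E 0.57 M; G 74 mM (held); time 10 s

- X.J at 10 s, in percent of the E charged
- concentration of J in solution at 10 s, in percent of saturation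

Keep a ledger of E, the limiting reagent: in the same time, transfer from G can deliver 221%, far more than the dissolving can. You need J first. Transfer from G at 1.7 s⁻¹ is much faster than the loss of J to D at 0.11 s⁻¹, so I hold J steady at 69.5 mM, dropping the way back from D. Dissolved X then reacts with J at a pseudo-first-order constant k′ of 0.0605 s⁻¹. X gains from E and loses to J, so while solid lasts it climbs exponentially towards a steady level.

Its time constant, the filling time τ of X, is one over the sum of the dissolving coefficient and k′: 9.95 s. The level it climbs towards is the dissolving coefficient times the solubility times τ: 0.191 M.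

Now the entries at 10 s, in shares of the charged E. First, X in solution: 21.3%. Second, integrating k′[X] over time gives 7.48% that has reacted with J. Third, X.J is lost to L and J.X.J at 0.214 s⁻¹; integrating its balance, without the way back from L, leaves 3.92% as X.J, so 3.56% sits in L and J.X.J. Last, the solid E, 71.2%, closes the books. Putting X back into the balance of J gives 88.8% of saturation, which is lower than the J I assumed.

The forecast gives 4% (3.3% to 4.8%) and 88% of saturation (85% to 91%), holding that “X.J is lost to L and J.X.J about as fast as it builds”.

The flask gives 4.10% and 88.5%. With τ, X was reckoned at 21.3% of the charged E, and it stood at 21.5%. Carry τ to the same flask read at 40 s: the filling is then 98.2% done, which puts X at 32.9%, and that flask holds 34.8%, with 7.25% of E still solid.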